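**Plan**

- Retrosynthesis: the naphthazarin is traced back (tautomerization, one alcohol oxidation, desilylation, oxidative de-ethylation of ring A) to a 5,8-diethoxy-1,4-bis(silyloxy)-1,4-dihydronaphthalene. Cutting C4a–C8a, C5–C6 and C7–C8 leaves acetylene (C6, C7) and a 1,7-diyne.
- Enabling feature: ring A is a benzene with oxygen on C5 and C8, and its C4a and C8a are bridged by C4–C3–C2–C1 of ring B. Both rings therefore map onto one [2+2+2] union of acetylene with a diyne whose two alkynes are ynol ethers.
- The diyne is cut at C1–C8a and C4–C4a into a (Z)-enedial and two ethoxyacetylides, and the enedial is an opened 3-substituted furan. The side chain is cut at C1'–C2' (allylation of 3-furaldehyde), at the ester C–O, and at C3'=C4' (cross-metathesis).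
- Forward: the side chain is built on the furan, the furan is opened, two alkynes are added, and rings B and A close together in one step. The prenyl terminus and the quinone/hydroquinone pattern follow.
- Stereochemistry: the only stereocentre of the target, C1' (R), is set by reagent-controlled Brown allylboration in step 1, and no later step breaks a bond to it. The ring-B carbinol centres are carried as mixtures and end as carbonyl carbons.

Key step: step 6

Remark on the chemistry: locants C1–C8a are those of the naphthalene core of the target and C1'–C5' those of the side chain. The facial sense of the allylboration of 3-furaldehyde is assumed to follow that known for benzaldehyde and other heteroaryl aldehydes.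

**Route**

Step 1
Reactants: 1 3-furaldehyde (furan-3-carbaldehyde)
Product: 3 (1R)-1-(furan-3-yl)but-3-en-1-ol, via diisopinocampheylborinate 2 (not isolated)
Conditions: (+)-Ipc2B(allyl) (salt-free, 1.2 equiv), Et2O/pentane, −100 °C to −78 °C; then 3 M NaOH, 30% H2O2, 0 °C to rt
Reagents that add atoms: (+)-B-allyldiisopinocampheylborane, C=CCB([C@H]1C[C@H]2C[C@@H]([C@@H]1C)C2(C)C)[C@H]1C[C@H]2C[C@@H]([C@@H]1C)C2(C)C
Why: Brown allylboration through a closed chair transition state, in which the (−)-α-pinene-derived reagent delivers allyl to the Re face of aryl and heteroaryl aldehydes (its antipode turns benzaldehyde into the S carbinol), so C1' should be set as R under reagent control before alkaline H2O2 releases 3 from borinate 2.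

Step 2
Reactants: 3 (1R)-1-(furan-3-yl)but-3-en-1-ol; 4 isovaleryl chloride (3-methylbutanoyl chloride)
Product: 5 (1R)-1-(furan-3-yl)but-3-en-1-yl 3-methylbutanoate
Conditions: Et3N, DMAP (cat.), CH2Cl2, 0 °C to rt
Reagents that add atoms: none
Why: DMAP-catalysed O-acylation by an acid chloride breaks no bond to C1', so the configuration is kept, and the isovalerate is both the ester of the target and the protecting group for this oxygen to the end.

Step 3
Reactants: 5 (1R)-1-(furan-3-yl)but-3-en-1-yl 3-methylbutanoate
Product: 7 (2Z)-2-[(1R)-1-(3-methylbutanoyloxy)but-3-en-1-yl]but-2-enedial, via furan endoperoxide 6 (not isolated)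
Conditions: O2, visible light, tetraphenylporphyrin (cat.), CH2Cl2, −78 °C; then Me2S, −78 °C to 0 °C; used crude
Reagents that add atoms: dioxygen, O=O
Why: [4+2] cycloaddition of singlet oxygen to the furan and reduction of endoperoxide 6 by Me2S is the standard opening of 2,5-unsubstituted furans to cis-enedials with the Z geometry inherited from the ring, and the monosubstituted alkene and the ester are inert to singlet oxygen, which is why the trisubstituted prenyl terminus is not yet in place.

Step 4
Reactants: 7 (2Z)-2-[(1R)-1-(3-methylbutanoyloxy)but-3-en-1-yl]but-2-enedial; 8 ethoxyacetylene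
Product: 9 (4E)-1,8-diethoxy-4-[(1R)-1-(3-methylbutanoyloxy)but-3-en-1-yl]oct-4-ene-1,7-diyne-3,6-diol (the two carbinol carbons cis on the alkene; mixture at C3 and C6)
Conditions: 8 (3.0 equiv), n-BuLi (2.9 equiv), THF, −78 °C; crude 7 in THF added, −78 °C to −40 °C; sat. aq. NH4Cl at −78 °C
Reagents that add atoms: none
Why: twofold 1,2-addition of a lithium alkoxyacetylide to aldehydes, run by inverse addition into excess reagent so that the intermediate lactolate is opened by the second equivalent and quenched cold so that the alkoxides neither attack nor take over the isovalerate; the two new carbinol centres should form unselectively and are left as a mixture because both end as carbonyl carbons.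

Step 5
Reactants: 9 (4E)-1,8-diethoxy-4-[(1R)-1-(3-methylbutanoyloxy)but-3-en-1-yl]oct-4-ene-1,7-diyne-3,6-diol
Product: 10 (4Z)-3,6-bis(tert-butyldimethylsilyloxy)-1,8-diethoxy-4-[(1R)-1-(3-methylbutanoyloxy)but-3-en-1-yl]oct-4-ene-1,7-diyne (same geometry as 9; the descriptor changes with the silyl groups)
Conditions: TBSCl, imidazole, DMAP (cat.), DMF, 0 °C to rt
Reagents that add atoms: tert-butyldimethylsilyl chloride, CC(C)(C)[Si](C)(C)Cl
Why: silylation with a silyl chloride and imidazole under buffered, non-acidic conditions caps the γ-hydroxy ynol ethers, which blocks their Meyer–Schuster rearrangement to unsaturated esters and gives ethers that should survive rhodium, ruthenium and cerium in steps 6 to 8.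

Step 6
Reactants: 10 (4Z)-3,6-bis(tert-butyldimethylsilyloxy)-1,8-diethoxy-4-[(1R)-1-(3-methylbutanoyloxy)but-3-en-1-yl]oct-4-ene-1,7-diyne; 11 acetylene
Product: 12 (1R)-1-[1,4-bis(tert-butyldimethylsilyloxy)-5,8-diethoxy-1,4-dihydronaphthalen-2-yl]but-3-en-1-yl 3-methylbutanoate (mixture at C1 and C4)
Conditions: RhCl(PPh3)3 (10 mol%), 11 (1 atm), toluene, 40 °C, 10 added slowly
Reagents that add atoms: none
Why: Proposed new method: RhCl(PPh3)3 loses a phosphine, binds both ynol ether units of 10 and couples them oxidatively to a 2,5-diethoxyrhodacyclopentadiene of trivalent rhodium, which forms C4a–C8a and closes ring B as the six-membered carbocycle fused to the metallacycle; acetylene then inserts and reductive elimination forms C5–C6 and C7–C8, closing ring A as a benzene ring in the [2+2+2] sense and returning monovalent rhodium. The closest known reaction type is the RhCl(PPh3)3-catalysed co-cyclization of tethered 1,6- and 1,7-diynes with acetylene gas, which tolerates a nitrogen-substituted (ynamide) terminus, while 1-alkoxyalkynes are known only as the external partner in rhodium-catalysed cyclotrimerizations; a diyne with two ynol ether termini has not been used. No stereocentre is created: C1' is a spectator and the two silyloxy carbons stay as a mixture. The step needs chemoselectivity for cross-cyclization over diyne dimerization and over engagement of the vinyl group, which the (Z)-alkene (holding the two alkynes syn and within reach), the bulk of the silyloxy groups next to the internal alkynes, slow addition of 10 and a standing excess of acetylene should secure. The neutral chloride complex is chosen over cationic rhodium so that the acid-sensitive ynol ethers are not hydrated or rearranged.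

Step 7
Reactants: 12 (1R)-1-[1,4-bis(tert-butyldimethylsilyloxy)-5,8-diethoxy-1,4-dihydronaphthalen-2-yl]but-3-en-1-yl 3-methylbutanoate
Product: 13 (1R)-1-[1,4-bis(tert-butyldimethylsilyloxy)-5,8-diethoxy-1,4-dihydronaphthalen-2-yl]-4-methylpent-3-en-1-yl 3-methylbutanoate
Conditions: second-generation Grubbs catalyst RuCl2(H2IMes)(PCy3)(=CHPh) (5 mol%), 2-methyl-2-butene/CH2Cl2 1:1, 35 °C, sealed tube
Reagents that add atoms: 2-methyl-2-butene, CC=C(C)C
Why: olefin cross-metathesis of a monosubstituted alkene with 2-methyl-2-butene in large excess installs the trisubstituted prenyl terminus with loss of propene; it is placed here because the ynol ethers of 10 would enter enyne metathesis, while the hindered trisubstituted ring-B alkene of 12 should be inert to the ruthenium carbene.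

Step 8
Reactants: 13 (1R)-1-[1,4-bis(tert-butyldimethylsilyloxy)-5,8-diethoxy-1,4-dihydronaphthalen-2-yl]-4-methylpent-3-en-1-yl 3-methylbutanoate
Product: 14 (1R)-1-[1,4-bis(tert-butyldimethylsilyloxy)-5,8-dioxo-1,4,5,8-tetrahydronaphthalen-2-yl]-4-methylpent-3-en-1-yl 3-methylbutanoate
Conditions: (NH4)2Ce(NO3)6 (2.5 equiv), MeCN/H2O 4:1, 0 °C, 15 min
Reagents that add atoms: water, O
Why: oxidative dealkylation of a p-dialkoxybenzene to the p-quinone by tetravalent cerium (two one-electron oxidations, ipso attack of water, loss of ethanol) should be fast here because ring A is still an electron-rich 2,3-dialkyl-1,4-diethoxybenzene and not yet fused to a quinone, and the short exposure at 0 °C should leave the TBS ethers, the ester and the trisubstituted alkene untouched.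

Step 9
Reactants: 14 (1R)-1-[1,4-bis(tert-butyldimethylsilyloxy)-5,8-dioxo-1,4,5,8-tetrahydronaphthalen-2-yl]-4-methylpent-3-en-1-yl 3-methylbutanoate
Product: 15 (1R)-1-(1,4-dihydroxy-5,8-dioxo-1,4,5,8-tetrahydronaphthalen-2-yl)-4-methylpent-3-en-1-yl 3-methylbutanoate
Conditions: 48% aq. HF/MeCN 1:19, 0 °C to rt; used at once
Reagents that add atoms: none
Why: fluoride-driven cleavage of the two secondary TBS ethers under weakly acidic, non-nucleophilic conditions; the carbinols sit next to an electron-poor quinone, so ionization is not assisted, and the ester, the alkene and C1' should be unaffected.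

Step 10
Reactants: 15 (1R)-1-(1,4-dihydroxy-5,8-dioxo-1,4,5,8-tetrahydronaphthalen-2-yl)-4-methylpent-3-en-1-yl 3-methylbutanoate
Product: 17 isovalerylshikonin [(1R)-1-(5,8-dihydroxy-1,4-dioxo-1,4-dihydronaphthalen-2-yl)-4-methylpent-3-en-1-yl 3-methylbutanoate], via hydroxy-trione 16 (not isolated)
Conditions: Dess–Martin periodinane (1.2 equiv), CH2Cl2, 0 °C to rt
Reagents that add atoms: none
Why: Dess–Martin oxidation of one allylic carbinol (the less hindered C4–OH) gives hydroxy-trione 16, whose remaining carbinol C–H is γ to a quinone carbonyl, so enolization and proton shift should aromatize ring A and deliver the 5,8-dihydroxy-1,4-naphthoquinone directly; the chelated naphthazarin is not oxidized further and C1' is untouched, so the R configuration from step 1 is carried into 17.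

**Compound list**

1 | 3-furaldehyde (furan-3-carbaldehyde) | O=Cc1ccoc1 | starting material
2 | (1R)-1-(furan-3-yl)but-3-en-1-yl diisopinocampheylborinate (not isolated) | C=CC[C@@H](OB([C@H]1C[C@H]2C[C@@H]([C@@H]1C)C2(C)C)[C@H]1C[C@H]2C[C@@H]([C@@H]1C)C2(C)C)c1ccoc1 | intermediate
3 | (1R)-1-(furan-3-yl)but-3-en-1-ol | C=CC[C@@H](O)c1ccoc1 | intermediate
4 | isovaleryl chloride (3-methylbutanoyl chloride) | CC(C)CC(=O)Cl | starting material
5 | (1R)-1-(furan-3-yl)but-3-en-1-yl 3-methylbutanoate | C=CC[C@@H](OC(=O)CC(C)C)c1ccoc1 | intermediate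
6 | (1R)-1-(2,3,7-trioxabicyclo[2.2.1]hept-5-en-5-yl)but-3-en-1-yl 3-methylbutanoate (furan endoperoxide, bridgeheads as a mixture, not isolated) | C=CC[C@@H](OC(=O)CC(C)C)C1=CC2OOC1O2 | intermediate
7 | (2Z)-2-[(1R)-1-(3-methylbutanoyloxy)but-3-en-1-yl]but-2-enedial | O=C/C=C(/[C@H](OC(=O)CC(C)C)CC=C)C=O | intermediate
8 | ethoxyacetylene (ethoxyethyne) | CCOC#C | starting material
9 | (4E)-1,8-diethoxy-4-[(1R)-1-(3-methylbutanoyloxy)but-3-en-1-yl]oct-4-ene-1,7-diyne-3,6-diol (carbinol carbons cis on the alkene, mixture at C3 and C6) | CCOC#CC(O)/C=C(/[C@H](OC(=O)CC(C)C)CC=C)C(O)C#COCC | intermediate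
10 | (4Z)-3,6-bis(tert-butyldimethylsilyloxy)-1,8-diethoxy-4-[(1R)-1-(3-methylbutanoyloxy)but-3-en-1-yl]oct-4-ene-1,7-diyne (mixture at C3 and C6) | CCOC#CC(O[Si](C)(C)C(C)(C)C)/C=C(/[C@H](OC(=O)CC(C)C)CC=C)C(O[Si](C)(C)C(C)(C)C)C#COCC | intermediate
11 | acetylene | C#C | starting material
12 | (1R)-1-[1,4-bis(tert-butyldimethylsilyloxy)-5,8-diethoxy-1,4-dihydronaphthalen-2-yl]but-3-en-1-yl 3-methylbutanoate (mixture at C1 and C4) | C=CC[C@@H](OC(=O)CC(C)C)C1=CC(O[Si](C)(C)C(C)(C)C)c2c(OCC)ccc(OCC)c2C1O[Si](C)(C)C(C)(C)C | intermediate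
13 | (1R)-1-[1,4-bis(tert-butyldimethylsilyloxy)-5,8-diethoxy-1,4-dihydronaphthalen-2-yl]-4-methylpent-3-en-1-yl 3-methylbutanoate (mixture at C1 and C4) | CC(C)=CC[C@@H](OC(=O)CC(C)C)C1=CC(O[Si](C)(C)C(C)(C)C)c2c(OCC)ccc(OCC)c2C1O[Si](C)(C)C(C)(C)C | intermediate
14 | (1R)-1-[1,4-bis(tert-butyldimethylsilyloxy)-5,8-dioxo-1,4,5,8-tetrahydronaphthalen-2-yl]-4-methylpent-3-en-1-yl 3-methylbutanoate (mixture at C1 and C4) | CC(C)=CC[C@@H](OC(=O)CC(C)C)C1=CC(O[Si](C)(C)C(C)(C)C)C2=C(C1O[Si](C)(C)C(C)(C)C)C(=O)C=CC2=O | intermediate
15 | (1R)-1-(1,4-dihydroxy-5,8-dioxo-1,4,5,8-tetrahydronaphthalen-2-yl)-4-methylpent-3-en-1-yl 3-methylbutanoate (mixture at C1 and C4) | CC(C)=CC[C@@H](OC(=O)CC(C)C)C1=CC(O)C2=C(C1O)C(=O)C=CC2=O | intermediate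
16 | (1R)-1-(1-hydroxy-4,5,8-trioxo-1,4,5,8-tetrahydronaphthalen-2-yl)-4-methylpent-3-en-1-yl 3-methylbutanoate (mixture at C1, not isolated) | CC(C)=CC[C@@H](OC(=O)CC(C)C)C1=CC(=O)C2=C(C1O)C(=O)C=CC2=O | intermediate
17 | isovalerylshikonin, (1R)-1-(5,8-dihydroxy-1,4-dioxo-1,4-dihydronaphthalen-2-yl)-4-methylpent-3-en-1-yl 3-methylbutanoate | CC(C)=CC[C@@H](OC(=O)CC(C)C)C1=CC(=O)c2c(O)ccc(O)c2C1=O | target

**Totals and risks**

Total step count: 10. Longest linear sequence: 10 steps (from 1).

Step 6 (the proposed new method). Oxidative coupling of two electron-rich, hindered ynol ether units on rhodium may be slower than acetylene oligomerization. It may also be slower than coupling of one ynol ether with two acetylenes, which would leave ring B open, or than metal-induced decomposition of the ynol ethers. The fallback uses known chemistry only, sets out from 5 and comes back at 17; it uses the furan of 5 as a Diels–Alder diene instead of as an enedial source. 3,6-Dimethoxy-2-(trimethylsilyl)phenyl trifluoromethanesulfonate and CsF in MeCN should generate 3,6-dimethoxybenzyne F1, which adds across the furan to give the 1,4-epoxy-1,4-dihydronaphthalene F2. Catalytic CF3CO2H in CH2Cl2 should isomerize the oxygen bridge to the 1-naphthol F3 and its regioisomer, the 4-hydroxy compound F4. PhI(OAc)2 in aqueous MeCN should oxidize both to the same 5,8-dimethoxy-1,4-naphthoquinone F5. Cross-metathesis with 2-methyl-2-butene as in step 7 should give the prenyl quinone F6. AgO with 6 M HNO3 in dioxane should remove both methyl groups oxidatively to give the naphthalene-1,4,5,8-tetraone F7, and aqueous Na2S2O4 should reduce this to 17.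

Step 9. Once the silyl groups are off, the ene-diol flanked by the quinone may lose water by vinylogous β-elimination and aromatize to a 5-hydroxy-1,4-naphthoquinone. That product is one oxygen short and cannot be brought back. The fallback sets out from 13 and comes back at 17; it reverses the order of the oxidations so that no free diol ever sits next to a quinone. Bu4NF buffered with AcOH in THF should desilylate 13 at the electron-rich arene stage to the diethoxy diol F8. MnO2 in CH2Cl2 should oxidize ring B of F8 to the 5,8-diethoxy-1,4-naphthoquinone F9. AgO/HNO3 should then take F9 to the tetraone F7 already met in the fallback for step 6, and Na2S2O4 should reduce it to 17.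

Step 4. The first lithium alkoxide may close onto the second aldehyde as a lactolate, so that the second addition stalls at −78 °C. Warming to reopen it invites acyl transfer from the neighbouring isovalerate or attack at the ester, and the enedial may isomerize to the E form before it reacts. The fallback sets out from 7 and comes back at 9; it replaces the stoichiometric lithium acetylide by 1-ethoxy-2-(trimethylsilyl)ethyne with a catalytic fluoride source (Bu4N Ph3SiF2, THF, −20 °C). Each alkoxide should be silylated as it forms by transfer from the silylalkyne, so no free alkoxide persists, and the product is the bis(trimethylsilyl) ether F10. NH4F in MeOH at 0 °C should then remove the trimethylsilyl groups and give 9.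

**Further compounds**

F1 | step 6 | 3,6-dimethoxybenzyne (1,4-dimethoxy-2,3-didehydrobenzene, transient) | COC1=CC=C(OC)C#C1
F2 | step 6 | (1R)-1-(5,8-dimethoxy-1,4-dihydro-1,4-epoxynaphthalen-2-yl)but-3-en-1-yl 3-methylbutanoate (bridgeheads as a mixture) | C=CC[C@@H](OC(=O)CC(C)C)C1=CC2OC1c1c(OC)ccc(OC)c12
F3 | step 6 | (1R)-1-(1-hydroxy-5,8-dimethoxynaphthalen-2-yl)but-3-en-1-yl 3-methylbutanoate | C=CC[C@@H](OC(=O)CC(C)C)c1ccc2c(OC)ccc(OC)c2c1O
F4 | step 6 | (1R)-1-(4-hydroxy-5,8-dimethoxynaphthalen-2-yl)but-3-en-1-yl 3-methylbutanoate | C=CC[C@@H](OC(=O)CC(C)C)c1cc(O)c2c(OC)ccc(OC)c2c1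
F5 | step 6 | (1R)-1-(5,8-dimethoxy-1,4-dioxo-1,4-dihydronaphthalen-2-yl)but-3-en-1-yl 3-methylbutanoate | C=CC[C@@H](OC(=O)CC(C)C)C1=CC(=O)c2c(OC)ccc(OC)c2C1=O
F6 | step 6 | (1R)-1-(5,8-dimethoxy-1,4-dioxo-1,4-dihydronaphthalen-2-yl)-4-methylpent-3-en-1-yl 3-methylbutanoate | CC(C)=CC[C@@H](OC(=O)CC(C)C)C1=CC(=O)c2c(OC)ccc(OC)c2C1=O
F7 | step 6 | (1R)-4-methyl-1-(1,4,5,8-tetraoxo-1,4,5,8-tetrahydronaphthalen-2-yl)pent-3-en-1-yl 3-methylbutanoate | CC(C)=CC[C@@H](OC(=O)CC(C)C)C1=CC(=O)C2=C(C1=O)C(=O)C=CC2=O
F8 | step 9 | (1R)-1-(5,8-diethoxy-1,4-dihydroxy-1,4-dihydronaphthalen-2-yl)-4-methylpent-3-en-1-yl 3-methylbutanoate (mixture at C1 and C4) | CC(C)=CC[C@@H](OC(=O)CC(C)C)C1=CC(O)c2c(OCC)ccc(OCC)c2C1O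
F9 | step 9 | (1R)-1-(5,8-diethoxy-1,4-dioxo-1,4-dihydronaphthalen-2-yl)-4-methylpent-3-en-1-yl 3-methylbutanoate | CC(C)=CC[C@@H](OC(=O)CC(C)C)C1=CC(=O)c2c(OCC)ccc(OCC)c2C1=O
F10 | step 4 | (4Z)-1,8-diethoxy-4-[(1R)-1-(3-methylbutanoyloxy)but-3-en-1-yl]-3,6-bis(trimethylsilyloxy)oct-4-ene-1,7-diyne (mixture at C3 and C6) | CCOC#CC(O[Si](C)(C)C)/C=C(/[C@H](OC(=O)CC(C)C)CC=C)C(O[Si](C)(C)C)C#COCC
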